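**Conventions.** Compounds carry the numbers 1–18 of the steps below. Core locants are those of the target and are kept for every bicyclic intermediate, even where lowest-locant rules would number differently: C1 allyl bridgehead, C2 vinyl CH, C3 enol-ether carbon, C4 carbinol, C5 methoxy bridgehead, C6 aryl CH, C7 methyl CH, C8 bridging carbonyl carbon. "Endo" means under the C2–C4 bridge, "exo" means on the side of C8.

## Analysis of the target

Target 18 is a bicyclo[3.2.1]oct-2-en-8-one. A six-membered ring (C1, C2, C3, C4, C5, C8) and a five-membered ring (C1, C7, C6, C5, C8) share the unit C1–C8–C5. All five stereocentres (1R,4S,5R,6S,7R) are contiguous. C1 is an all-carbon quaternary bridgehead and C5 an oxygenated one; the aryl group at C6 is endo, the methyl group at C7 is exo and trans to it, and the C4 hydroxyl lies on the endo face, anti to C8. The methyl enol ether next to an allylic alcohol is acid-labile. The C4 hydroxyl and the C8 ketone form an aldol unit across C5 that can open under base; the phenol is free, and the terminal alkene rules out hydrogenolysis. The difficulty is the density: two fully substituted bridgeheads, each beside a tertiary stereocentre, and no stereocentre outside the bicycle from which absolute configuration could be relayed. The strategy rests on C4, C5 and C8 being three contiguous oxygen-bearing carbons, with C5 holding both an oxygen and the bond to C6. Moving C6 from C5 to C4, an α-ketol relationship, converts the skeleton into a bicyclo[2.2.2]octenone, the cycloadduct of an arene-derived cyclohexa-2,4-dienone and a β-methylstyrene.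

## Retrosynthetic reasoning

**18 ⇒ 17 ⇒ 16.** No skeletal bond is cut. The phenol is unmasked last, and the C4 carbinol is traced back to the C4 ketone of 16. The carbinol is made late because it belongs to the aldol unit and sits beside the enol ether. The reduction must deliver hydride to C4 from the C8 side; the endo aryl group at C6 covers the other face, so the substrate should supply this selectivity.

**16 ⇒ 15 ⇒ 14.** The C8 carbonyl is kept as its dimethyl ketal and the C5 methoxy group is traced back to a tertiary hydroxyl. The ketal is removed while C4 is still a ketone, because an α-methoxy enone resists acid far better than the enol ether/allylic alcohol of 17. The forward steps must cap a hindered tertiary alcohol and then hydrolyse a hindered ketal without touching the enone.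

**14 ⇒ 13 ⇒ 12.** This is the skeletal disconnection. The bond C5–C6 is cut and C6 is reconnected to C4, while the carbonyl moves from C4 to C5. It is the only 1,2-relocation that turns the bridged skeleton into a Diels–Alder-shaped bicyclo[2.2.2]octenone with oxygen at both carbons involved. What is gained is a cycloadduct in which all ring carbons come from two aromatic compounds. The forward shift has to move C6 and not C3, with retention at C6. Conjugation of the new C4 ketone with the C2=C3 enol ether should pull a reversible shift that way.

**12 ⇒ 9 + 11.** The bonds C1–C7 and C4–C6 are cut. This retro-[4+2] separates a fully functionalised dienone (C1, C2, C3, C4 as diene; C5 carbonyl; C8 ketal) from a styrene that brings C6, C7, the aryl and the methyl group. One step would then form two skeletal bonds, one ring and four stereocentres. The forward reaction must control regiochemistry, endo orientation of the aryl group and the face of the achiral dienone. The last of these needs a chiral catalyst.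

**9 ⇒ 8.** The dienone is the dearomatised form of a guaiacol-type phenol. The C5 carbonyl comes from the phenolic oxygen and the C8 ketal from the neighbouring methoxy-bearing carbon. Oxidation in an alcohol solvent has to add the second methoxy group at that carbon.

**8 ⇒ 6 ⇒ 4 + 5 ⇒ 3 ⇒ 2 ⇒ 1.** The problem in 8 is a catechol with one oxygen acetylated and the other free, on a ring that offers almost no bias between them. It is solved by construction: the free oxygen is carried as a formyl group and revealed by Dakin oxidation only after the other oxygen has been acetylated. The allyl group is traced to a bromide coupled with 5. The bromide goes to the position para to the phenol of 2, and the formyl group to the single free ortho position of 1.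

**11 ⇒ 10.** The phenol of 10 is silylated with a group bulky enough to survive methoxide and dilute acid.

## Alternatives that were turned down

**Alternative 1:** annulation of the three-carbon bridge onto a cyclopentanone. The bonds C1–C2 and C4–C5 are cut. In the forward step the silyl enol ether A1 would be C-acylated at C1 by the bis-acid chloride A2, and the enol then formed at C5 would be acylated by the second acid chloride, an Effenberger-type cyclisation. The product would be trione A3, drawn as its C2 enol.
- For it: C6 and C7 would come from the chiral pool, so absolute configuration is secure. The C8 ketone is present from the start and needs no unmasking. Both bridgeheads are made by polar C–C bond formation of a known kind. On these points it is stronger than the chosen route.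
- Against it: A1 is a cyclopentanone with four contiguous substituents and is itself a long synthesis. The first acylation must make a quaternary carbon at a tetrasubstituted enol ether, where O-acylation competes. A3 carries an oxygen at C2 that the target lacks. Its removal needs a regioselective distinction between the C2 and C4 oxygens of a nearly symmetric enolised 1,3-diketone, then triflation and reduction, before the route reaches the stage of 16.
- Comparison: the chosen strategy takes the C2–C4 oxidation pattern directly from the arene and makes its precursor in six steps from a simple phenol. It pays with an untested asymmetric step.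

**Alternative 2:** radical bicyclisation of an acyclic aldehyde. The bonds C2–C3 and C1–C7 are cut. A thiyl radical would abstract the formyl hydrogen of A4. The acyl radical at C3 would add to the terminal methylene (C2) of the α-allyl enone, and the resulting C1 radical would close onto the internal vinyl carbon C7. Hydrogen transfer from the thiol would create the methyl group and give dione A5.
- For it: two rings and two bonds from an open chain, with no reagent incorporated. The bicyclo[3.2.1] skeleton is made directly, and C4, C5 and C6 could be set in advance by acyclic methods. On directness of skeleton formation it is stronger than the chosen route.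
- Against it: an α-silyloxy acyl radical loses carbon monoxide readily. The acyl radical can also close in a five-membered mode onto the C6 vinyl group, and the thiyl radical adds to the three alkenes. A4 holds a quaternary α-methoxy ketone between two stereocentres next to a polymerisable α-methylene ketone and is hard to assemble. A5 still needs regioselective O-methylation of the C3 ketone towards C2, not C4.
- Comparison: the chosen strategy concentrates its risk in one bimolecular step between two stable, easily made partners.

**Alternative 3:** rhodium-catalysed arylation with aldol closure. The bonds C6–aryl and C4–C5 are cut. An arylrhodium species of monovalent rhodium, formed from boronic acid A7, would add to C6 of cyclopentenone A6 anti to the C7 methyl group. The rhodium enolate at C5 would then attack the tethered aldehyde C4 and give A8, a silyl ether of the target.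
- For it: the aryl group enters late, three stereocentres are set at once and the product is one deprotection from the target. The reaction class is established for enone–aldehydes. In end-game economy and precedent for the key step it is stronger than the chosen route.
- Against it: the difficulty is moved into A6. Its quaternary C1 (allyl plus a geometrically defined methoxy-enal chain) beside the C7 stereocentre needs a multi-step enantioselective synthesis. A 2-methoxy-enone is a deactivated acceptor, while the arylrhodium can add to the aldehyde or to the enal. The aldol is reversible, so the C4 configuration is not secure.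
- Comparison: the chosen strategy has a longer end game and a new key step. In return its precursor is achiral and short, and both quaternary carbons and four stereocentres are made together.

Key step: step 8

Remark: 1 is treated as a catalogue compound.
Remark: no model predicts which antipode of the oxazaborolidinium catalyst opens the required face of 9; the two are equally available, and whichever delivers 12 as drawn is taken.

## Route

Step 1
Reactants: 1 2,5-dimethoxyphenol
Product: 2 2-hydroxy-3,6-dimethoxybenzaldehyde
Conditions: MgCl2, Et3N, (CH2O)n, MeCN, reflux
Reagents that add atoms: paraformaldehyde (as formaldehyde), C=O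
Why: Casnati–Skattebøl ortho-formylation; the magnesium phenoxide directs formaldehyde to the only free ortho position of 1, and a second formaldehyde oxidises the benzylic alkoxide by hydride transfer.

Step 2
Reactants: 2 2-hydroxy-3,6-dimethoxybenzaldehyde
Product: 3 5-bromo-2-hydroxy-3,6-dimethoxybenzaldehyde
Conditions: NBS, MeCN, 0 °C to rt
Reagents that add atoms: N-bromosuccinimide, O=C1CCC(=O)N1Br
Why: Electrophilic aromatic bromination; the position para to the free hydroxyl is also ortho to a methoxy group and meta to the formyl group, whereas the other free position is para to the formyl group, so one regioisomer is expected.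

Step 3
Reactants: 3 5-bromo-2-hydroxy-3,6-dimethoxybenzaldehyde
Product: 4 4-bromo-2-formyl-3,6-dimethoxyphenyl acetate
Conditions: Ac2O, pyridine, DMAP (cat.), CH2Cl2, rt
Reagents that add atoms: acetic anhydride, CC(=O)OC(C)=O
Why: Standard O-acetylation of a phenol; the acetyl group is placed while only one hydroxyl exists, so the later catechol monoester is regiodefined by construction.

Step 4
Reactants: 4 4-bromo-2-formyl-3,6-dimethoxyphenyl acetate; 5 allyltributylstannane
Product: 6 4-allyl-2-formyl-3,6-dimethoxyphenyl acetate
Conditions: Pd(PPh3)4 (5 mol %), toluene, 105 °C
Reagents that add atoms: none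
Why: Stille coupling of an aryl bromide with an allylstannane on zerovalent palladium; the neutral conditions spare the aryl acetate and the aldehyde, and without base the allyl group should not isomerise to propenyl.

Step 5
Reactants: 6 4-allyl-2-formyl-3,6-dimethoxyphenyl acetate
Product: 8 4-allyl-2-hydroxy-3,6-dimethoxyphenyl acetate, via aryl formate 7 (not isolated)
Conditions: mCPBA, CH2Cl2, 0 °C to rt; then MeOH, TsOH (cat.), 0 °C
Reagents that add atoms: 3-chloroperbenzoic acid, O=C(OO)c1cccc(Cl)c1
Why: Dakin-type Baeyer–Villiger oxidation; the electron-rich aryl group with an ortho methoxy substituent migrates in preference to hydride, and the aldehyde should react with the peracid faster than the monosubstituted alkene. The formate is transesterified under acid much faster than the acetate, and the absence of base prevents acetyl migration between the neighbouring oxygens.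

Step 6
Reactants: 8 4-allyl-2-hydroxy-3,6-dimethoxyphenyl acetate
Product: 9 2-acetoxy-5-allyl-3,6,6-trimethoxycyclohexa-2,4-dien-1-one
Conditions: PhI(OAc)2, MeOH, 0 °C
Reagents that add atoms: methanol, CO
Why: Oxidative dearomatisation of a 2-methoxyphenol with a trivalent iodine reagent; methanol attacks the methoxy-bearing ortho carbon, where positive charge is best stabilised, and gives the ortho-quinone monoketal (ring C5 = core C1, ring C2 = core C4, ring C1 = core C5, ring C6 = core C8). Substituents on three diene carbons should make 9 stable to self-dimerisation and isolable.

Step 7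
Reactants: 10 (E)-isoeugenol
Product: 11 (E)-triisopropyl[2-methoxy-4-(prop-1-en-1-yl)phenoxy]silane
Conditions: TIPSCl, imidazole, DMF, rt
Reagents that add atoms: triisopropylsilyl chloride, CC(C)[Si](Cl)(C(C)C)C(C)C
Why: Standard phenol silylation; the triisopropylsilyl ether is chosen over smaller silyl groups because it should survive catalytic methoxide and dilute acid later in the route.

Step 8
Reactants: 9 2-acetoxy-5-allyl-3,6,6-trimethoxycyclohexa-2,4-dien-1-one; 11 (E)-triisopropyl[2-methoxy-4-(prop-1-en-1-yl)phenoxy]silane
Product: 12 (1R,4R,6S,7R)-4-acetoxy-1-allyl-3,8,8-trimethoxy-6-[3-methoxy-4-(triisopropylsilyloxy)phenyl]-7-methylbicyclo[2.2.2]oct-2-en-5-one (core locants; aryl syn to the C2=C3 bridge, methyl syn to the ketal)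
Conditions: 3,3-diphenyl-1-(o-tolyl)tetrahydro-1H,3H-pyrrolo[1,2-c][1,3,2]oxazaborole·HNTf2 (20 mol %, enantiomer giving the (1R,4R,6S,7R)-adduct), CH2Cl2, −78 to −20 °C
Reagents that add atoms: none
Why: Proposed new method: the oxazaborolidinium ion is expected to bind the basic vinylogous-ester carbonyl (C5=O) of the achiral dienone 9, lower its LUMO and let the electron-rich alkene of 11 add in an inverse-demand, concerted but asynchronous [4+2] cycloaddition; the closest known reaction types are the thermal, racemic Diels–Alder reaction of masked ortho-benzoquinones with styrenes and the oxazaborolidinium-catalysed enantioselective Diels–Alder reaction of enones and quinones, whose combination with a linearly conjugated dienone as the diene is untested. The one new ring (C1, C2, C3, C4, C6, C7) closes suprafacially on both partners across C1 and C4 of the cyclohexadienone and so creates the bicyclo[2.2.2]octenone. Regiochemistry should follow frontier-orbital polarisation: the largest LUMO coefficient of the bound dienone lies at C1, δ to the carbonyl, and pairs with the methyl-bearing alkene carbon of 11, which has the largest HOMO coefficient, leaving the benzylic carbon to bond to C4. C6 and C7 come out trans because the (E)-geometry of 11 is transferred suprafacially. The aryl group at C6 should lie on the side of the C2=C3 bridge through the endo transition state, in which the arene overlaps the dienone π-system, and this places the C7 methyl on the ketal side. C1 and C4 are set by the choice between the two enantiotopic faces of 9, which only the catalyst can make: boron on the carbonyl oxygen together with a hydrogen bond from the protonated nitrogen to the C4 acetoxy carbonyl is proposed to hold the dienone against the diaryl shelf so that one face is covered. Self-dimerisation of 9, the usual competitor for such dienones, should be suppressed by its substituents, and the low temperature protects the acid-sensitive ketal and 11.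

Step 9
Reactants: 12 (1R,4R,6S,7R)-4-acetoxy-1-allyl-3,8,8-trimethoxy-6-[3-methoxy-4-(triisopropylsilyloxy)phenyl]-7-methylbicyclo[2.2.2]oct-2-en-5-one
Product: 14 (1R,5R,6S,7R)-1-allyl-5-hydroxy-3,8,8-trimethoxy-6-[3-methoxy-4-(triisopropylsilyloxy)phenyl]-7-methylbicyclo[3.2.1]oct-2-en-4-one, via bicyclo[2.2.2] ketol 13 (not isolated)
Conditions: NaOMe (0.3 equiv), MeOH/THF, 0 °C to rt
Reagents that add atoms: none
Why: Methanolysis of the bridgehead acetate frees the C4 alkoxide, which undergoes an α-ketol (acyloin) rearrangement: C6 migrates from C4 to the C5 carbonyl carbon with retention, so the aryl group that lay under the alkene bridge becomes endo, and the C5 configuration is fixed by the bicycle. The shift is reversible and should settle on 14, the only isomer whose new C4 ketone is conjugated with the C2=C3 enol ether.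

Step 10
Reactants: 14 (1R,5R,6S,7R)-1-allyl-5-hydroxy-3,8,8-trimethoxy-6-[3-methoxy-4-(triisopropylsilyloxy)phenyl]-7-methylbicyclo[3.2.1]oct-2-en-4-one
Product: 15 (1R,5R,6S,7R)-1-allyl-3,5,8,8-tetramethoxy-6-[3-methoxy-4-(triisopropylsilyloxy)phenyl]-7-methylbicyclo[3.2.1]oct-2-en-4-one
Conditions: MeOTf, 2,6-di-tert-butyl-4-methylpyridine, CH2Cl2, 0 to 40 °C
Reagents that add atoms: methyl trifluoromethanesulfonate, COS(=O)(=O)C(F)(F)F
Why: O-Methylation of a hindered tertiary alcohol with a hard methylating agent and a non-nucleophilic base; no alkoxide is formed, so the ketol cannot shift back while it is capped.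

Step 11
Reactants: 15 (1R,5R,6S,7R)-1-allyl-3,5,8,8-tetramethoxy-6-[3-methoxy-4-(triisopropylsilyloxy)phenyl]-7-methylbicyclo[3.2.1]oct-2-en-4-one
Product: 16 (1R,5S,6S,7R)-1-allyl-3,5-dimethoxy-6-[3-methoxy-4-(triisopropylsilyloxy)phenyl]-7-methylbicyclo[3.2.1]oct-2-ene-4,8-dione
Conditions: 2 M aq. HCl, THF, 40 °C
Reagents that add atoms: water, O
Why: Acid hydrolysis of the dimethyl ketal to the bridging ketone; the α-methoxy enone is a deactivated enol ether because its nucleophilic carbon is the electrophilic terminus of the enone, and the aryl triisopropylsilyl ether tolerates dilute acid. The C5 descriptor changes only because the substituent priorities change.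

Step 12
Reactants: 16 (1R,5S,6S,7R)-1-allyl-3,5-dimethoxy-6-[3-methoxy-4-(triisopropylsilyloxy)phenyl]-7-methylbicyclo[3.2.1]oct-2-ene-4,8-dione
Product: 17 (1R,4S,5R,6S,7R)-1-allyl-4-hydroxy-3,5-dimethoxy-6-[3-methoxy-4-(triisopropylsilyloxy)phenyl]-7-methylbicyclo[3.2.1]oct-2-en-8-one
Conditions: NaBH4, CeCl3·7H2O, MeOH, −78 °C
Reagents that add atoms: none
Why: Luche reduction; cerium-activated methoxyborohydrides should reduce the enone carbonyl in a 1,2-manner in preference to the saturated ketone, and C8 is also the more hindered carbonyl, lying between two fully substituted carbons. Hydride should reach C4 from the C8 side because the endo aryl group at C6 covers the opposite face, which gives the endo (4S) hydroxyl.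

Step 13
Reactants: 17 (1R,4S,5R,6S,7R)-1-allyl-4-hydroxy-3,5-dimethoxy-6-[3-methoxy-4-(triisopropylsilyloxy)phenyl]-7-methylbicyclo[3.2.1]oct-2-en-8-one
Product: 18 (1R,4S,5R,6S,7R)-1-allyl-4-hydroxy-6-(4-hydroxy-3-methoxyphenyl)-3,5-dimethoxy-7-methylbicyclo[3.2.1]oct-2-en-8-one (target)
Conditions: TBAF, AcOH, THF, 0 °C
Reagents that add atoms: none
Why: Fluoride cleavage of the aryl silyl ether; buffering with acetic acid keeps the medium near neutral, so the aldol unit (C4 hydroxyl, C8 ketone) should not open and the enol ether should not hydrolyse.

## Compound list

1 | 2,5-dimethoxyphenol | COc1ccc(OC)c(O)c1 | starting material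
2 | 2-hydroxy-3,6-dimethoxybenzaldehyde | COc1ccc(OC)c(C=O)c1O | intermediate
3 | 5-bromo-2-hydroxy-3,6-dimethoxybenzaldehyde | COc1cc(Br)c(OC)c(C=O)c1O | intermediate
4 | 4-bromo-2-formyl-3,6-dimethoxyphenyl acetate | COc1cc(Br)c(OC)c(C=O)c1OC(C)=O | intermediate
5 | allyltributylstannane | C=CC[Sn](CCCC)(CCCC)CCCC | starting material
6 | 4-allyl-2-formyl-3,6-dimethoxyphenyl acetate | C=CCc1cc(OC)c(OC(C)=O)c(C=O)c1OC | intermediate
7 | 4-allyl-2-(formyloxy)-3,6-dimethoxyphenyl acetate | C=CCc1cc(OC)c(OC(C)=O)c(OC=O)c1OC | intermediate
8 | 4-allyl-2-hydroxy-3,6-dimethoxyphenyl acetate | C=CCc1cc(OC)c(OC(C)=O)c(O)c1OC | intermediate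
9 | 2-acetoxy-5-allyl-3,6,6-trimethoxycyclohexa-2,4-dien-1-one | C=CCC1=CC(OC)=C(OC(C)=O)C(=O)C1(OC)OC | intermediate
10 | (E)-isoeugenol | C/C=C/c1ccc(O)c(OC)c1 | starting material
11 | (E)-triisopropyl[2-methoxy-4-(prop-1-en-1-yl)phenoxy]silane | C/C=C/c1ccc(O[Si](C(C)C)(C(C)C)C(C)C)c(OC)c1 | intermediate
12 | (1R,4R,6S,7R)-4-acetoxy-1-allyl-3,8,8-trimethoxy-6-[3-methoxy-4-(triisopropylsilyloxy)phenyl]-7-methylbicyclo[2.2.2]oct-2-en-5-one (core locants) | C=CC[C@@]12C=C(OC)[C@@](OC(C)=O)(C(=O)C1(OC)OC)[C@H](c1ccc(O[Si](C(C)C)(C(C)C)C(C)C)c(OC)c1)[C@H]2C | intermediate
13 | (1R,4R,6S,7R)-1-allyl-4-hydroxy-3,8,8-trimethoxy-6-[3-methoxy-4-(triisopropylsilyloxy)phenyl]-7-methylbicyclo[2.2.2]oct-2-en-5-one (core locants) | C=CC[C@@]12C=C(OC)[C@@](O)(C(=O)C1(OC)OC)[C@H](c1ccc(O[Si](C(C)C)(C(C)C)C(C)C)c(OC)c1)[C@H]2C | intermediate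
14 | (1R,5R,6S,7R)-1-allyl-5-hydroxy-3,8,8-trimethoxy-6-[3-methoxy-4-(triisopropylsilyloxy)phenyl]-7-methylbicyclo[3.2.1]oct-2-en-4-one | C=CC[C@@]12C=C(OC)C(=O)[C@@](O)(C1(OC)OC)[C@H](c1ccc(O[Si](C(C)C)(C(C)C)C(C)C)c(OC)c1)[C@H]2C | intermediate
15 | (1R,5R,6S,7R)-1-allyl-3,5,8,8-tetramethoxy-6-[3-methoxy-4-(triisopropylsilyloxy)phenyl]-7-methylbicyclo[3.2.1]oct-2-en-4-one | C=CC[C@@]12C=C(OC)C(=O)[C@@](OC)(C1(OC)OC)[C@H](c1ccc(O[Si](C(C)C)(C(C)C)C(C)C)c(OC)c1)[C@H]2C | intermediate
16 | (1R,5S,6S,7R)-1-allyl-3,5-dimethoxy-6-[3-methoxy-4-(triisopropylsilyloxy)phenyl]-7-methylbicyclo[3.2.1]oct-2-ene-4,8-dione | C=CC[C@@]12C=C(OC)C(=O)[C@@](OC)(C1=O)[C@H](c1ccc(O[Si](C(C)C)(C(C)C)C(C)C)c(OC)c1)[C@H]2C | intermediate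
17 | (1R,4S,5R,6S,7R)-1-allyl-4-hydroxy-3,5-dimethoxy-6-[3-methoxy-4-(triisopropylsilyloxy)phenyl]-7-methylbicyclo[3.2.1]oct-2-en-8-one | C=CC[C@@]12C=C(OC)[C@H](O)[C@@](OC)(C1=O)[C@H](c1ccc(O[Si](C(C)C)(C(C)C)C(C)C)c(OC)c1)[C@H]2C | intermediate
18 | (1R,4S,5R,6S,7R)-1-allyl-4-hydroxy-6-(4-hydroxy-3-methoxyphenyl)-3,5-dimethoxy-7-methylbicyclo[3.2.1]oct-2-en-8-one | C=CC[C@@]12C=C(OC)[C@H](O)[C@@](OC)(C1=O)[C@H](c1ccc(O)c(OC)c1)[C@H]2C | target

## Step count and least certain steps

Total: 13 steps. Longest linear sequence: 12 steps (steps 1–6 and 8–13, from 1 to 18); the second branch is step 7.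

**Step 8 (key step, proposed new method).** Three things are most likely to fail.
- Facial selectivity may be poor, because the dienone has no α-hydrogen of the kind that usually organises such catalyst complexes.
- The strongly acidic catalyst may ionise the ketal or oligomerise the electron-rich styrene, which opens stepwise cationic pathways.
- Rate may be low and endo selectivity eroded, since both diene termini are fully substituted and the C7 methyl group meets a ketal methoxy group in the endo-aryl transition state.

Fallback with known chemistry: 9 and 11 are heated without catalyst in toluene at about 120 °C in a sealed tube, the established thermal mode for this diene class. This should give 12 as a racemate, that is together with the mirror-image adduct F1. The two are separated by preparative chromatography on a cellulose-based chiral stationary phase. The detour sets out from 9 and 11 and comes back at 12; the correct antipode is recognised at the end by correlation with the natural product.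

**Step 9.** Methoxide may cleave the aryl silyl ether while the shift is still incomplete, or the equilibrium may stall at 13 or leak into migration of the vinyl carbon C3. Fallback: the operation is split. Brief deacetylation at low temperature (K2CO3, MeOH, −20 °C) allows 13 to be isolated. The neutral ketol is then rearranged with Al(OtBu)3 in toluene at 60 °C, where aluminium chelates the C4 oxygen and the C5 carbonyl and no free alkoxide is present. The detour sets out from 12 and comes back at 14; it makes no compound outside the list (F0).

**Step 12.** Reduction may also occur at C8, a strained α-alkoxy ketone, or hydride may not discriminate the two faces of C4 well enough. Fallback: 16 is reduced at both carbonyls with excess NaBH4 in MeOH to the C4,C8-diol F2. Its less hindered C4 hydroxyl is silylated (TESCl, imidazole) to the C4 triethylsilyl ether F3. The C8 alcohol, flanked by two quaternary carbons, is oxidised with Dess–Martin periodinane to the C8 ketone F4. TBAF/AcOH then removes both silyl groups. The detour sets out from 16 and comes back at 18.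

**Step 11.** Ionisation of a ketal flanked by two fully substituted carbons and an α-methoxy group may be slow, so that forcing acid starts to hydrolyse the C3 enol ether. Fallback: non-hydrolytic unmasking with iodotrimethylsilane made in the flask (Me3SiCl, NaI, MeCN, −20 °C). Silylation of one ketal oxygen and dealkylation of the oxocarbenium ion by iodide give the ketone without water having to reach the hindered carbon, and at a temperature where aryl and alkyl methyl ethers are not cleaved. The detour sets out from 15 and comes back at 16; it makes no compound outside the list (F0).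

**Step 10.** Methylation of the neutral, hydrogen-bonded tertiary alcohol may be too slow. Fallback: the alkoxide is alkylated in the flask of the rearrangement. Compound 12 is treated with one equivalent of NaOMe in THF/DMF at 0 °C, the rearranged sodium alkoxide is left to equilibrate, and MeI is then added. The detour sets out from 12 and comes back at 15; it makes no compound outside the list (F0).

## Further compounds

F1 | step 8 | mirror-image adduct, enantiomer of 12 | C=CC[C@]12C=C(OC)[C@](OC(C)=O)(C(=O)C1(OC)OC)[C@@H](c1ccc(O[Si](C(C)C)(C(C)C)C(C)C)c(OC)c1)[C@@H]2C
F0 | step 9 | none | none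
F2 | step 12 | C4,C8-diol from full reduction of 16 (C8 configuration open, erased on re-oxidation) | C=CC[C@@]12C=C(OC)[C@H](O)[C@@](OC)(C1O)[C@H](c1ccc(O[Si](C(C)C)(C(C)C)C(C)C)c(OC)c1)[C@H]2C
F3 | step 12 | C4 triethylsilyl ether of F2 | C=CC[C@@]12C=C(OC)[C@H](O[Si](CC)(CC)CC)[C@@](OC)(C1O)[C@H](c1ccc(O[Si](C(C)C)(C(C)C)C(C)C)c(OC)c1)[C@H]2C
F4 | step 12 | C8 ketone with C4 triethylsilyl ether | C=CC[C@@]12C=C(OC)[C@H](O[Si](CC)(CC)CC)[C@@](OC)(C1=O)[C@H](c1ccc(O[Si](C(C)C)(C(C)C)C(C)C)c(OC)c1)[C@H]2C
F0 | step 11 | none | none
F0 | step 10 | none | none
A1 | alternative 1 | trimethylsilyl enol ether of 2-allyl-5-methoxy-3-methyl-4-[3-methoxy-4-(triisopropylsilyloxy)phenyl]cyclopentanone, enolised towards the allyl-bearing carbon (3,4-trans; C5 open) | C=CCC1=C(O[Si](C)(C)C)C(OC)[C@H](c2ccc(O[Si](C(C)C)(C(C)C)C(C)C)c(OC)c2)[C@H]1C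
A2 | alternative 1 | methoxymalonyl dichloride | COC(C(=O)Cl)C(=O)Cl
A3 | alternative 1 | bicyclo[3.2.1]octane-2,4,8-trione as its C2 enol | C=CC[C@@]12C(O)=C(OC)C(=O)[C@@](OC)(C1=O)[C@H](c1ccc(O[Si](C(C)C)(C(C)C)C(C)C)c(OC)c1)[C@H]2C
A4 | alternative 2 | acyclic aldehyde with the α-allyl enone and the C6 vinyl group | O=C[C@H](O[Si](C)(C)C(C)(C)C)[C@@](OC)(C(=O)C(=C)CC=C)[C@H](c1ccc(O[Si](C)(C)C(C)(C)C)c(OC)c1)C=C
A5 | alternative 2 | bicyclo[3.2.1]octane-3,8-dione with the C4 silyl ether | C=CC[C@@]12CC(=O)[C@H](O[Si](C)(C)C(C)(C)C)[C@@](OC)(C1=O)[C@H](c1ccc(O[Si](C)(C)C(C)(C)C)c(OC)c1)[C@H]2C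
A6 | alternative 3 | 5-allyl-2-methoxy-5-[(E)-2-methoxy-3-oxoprop-1-en-1-yl]-4-methylcyclopent-2-en-1-one | C=CC[C@@]1(/C=C(\C=O)OC)C(=O)C(OC)=C[C@H]1C
A7 | alternative 3 | [4-(tert-butyldimethylsilyloxy)-3-methoxyphenyl]boronic acid | OB(O)c1ccc(O[Si](C)(C)C(C)(C)C)c(OC)c1
A8 | alternative 3 | tert-butyldimethylsilyl ether of the target phenol | C=CC[C@@]12C=C(OC)[C@H](O)[C@@](OC)(C1=O)[C@H](c1ccc(O[Si](C)(C)C(C)(C)C)c(OC)c1)[C@H]2C
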